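**Plan** (hydroazulene numbering: C1 CHOH, C2, C3 C(OH)iPr, C3a, C4 ester carbon, C5, C6 =C–Me, C7, C8, C8a C–Me)
- Cuts: the aryl ester at C4–O; C6=C7 (metathesis) and C4–C5 (acyl substitution), which open the seven-membered ring to a cyclopentane β-hydroxy ester; then the C3a–C8a bond of the five-membered ring (C1–C2–C3–C3a–C8a) is undone by re-inserting C4 between C3a and C8a, giving a 2,3-epoxycyclohexanone (C4=O, oxirane C3a–C3).
- Enabling feature: C3(OH)–C3a(H)–C4(O) is an aldol-type array on the cyclopentane and C8a is quaternary. C4 can therefore have been a ring carbonyl between a non-enolisable carbon and an oxirane, so that alkoxide attack at C4 forces C8a to shift to C3a (six → five).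
- Forward order: cyclohexane first (dione → ketol → 3-isopropyl enone → epoxy ketone), contraction to the cyclopentane, then the seven-membered ring by metathesis of the C8a allyl group with a C4 methallyl ketone, C4 reduction, esterification, desilylation.
- Stereochemistry: C8a and C1 from enzymatic desymmetrisation; C3 from epoxidation anti to the C1 silyloxy group; C3a by inversion in the 1,2-shift; C4 by hydroxyl-directed hydride delivery from C3–OH.

Key step: step 7

Assumption: the yeast reduction is taken to give the (2S,3S)-ketol (hydroxyl cis to allyl), as is usual for 2-allyl-2-methyl-1,3-diones, and silyl-protected acid 19 is taken as a purchased building block.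

**Step 1**
Reactants: 1 2-methylcyclohexane-1,3-dione; 2 allyl bromide
Product: 3 2-allyl-2-methylcyclohexane-1,3-dione
Conditions: 1 M aq NaOH, rt
Reagents that add atoms: allyl bromide (2), C=CCBr
Why: C-alkylation of the stabilised 1,3-dione enolate in water should create the prochiral quaternary carbon (future C8a); no stereocentre is formed.

**Step 2**
Reactants: 3 2-allyl-2-methylcyclohexane-1,3-dione
Product: 4 (2S,3S)-2-allyl-3-hydroxy-2-methylcyclohexan-1-one
Conditions: baker's yeast, sucrose, H2O, 30 °C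
Reagents that add atoms: none
Why: Enzymatic desymmetrising reduction of a 2,2-disubstituted cyclohexane-1,3-dione should select one enantiotopic carbonyl and one face, giving the hydroxyl cis to allyl and thereby fixing C8a and C1 of the target.

**Step 3**
Reactants: 4 (2S,3S)-2-allyl-3-hydroxy-2-methylcyclohexan-1-one
Product: 5 (2S,3S)-2-allyl-3-[(tert-butyldimethylsilyl)oxy]-2-methylcyclohexan-1-one
Conditions: TBSOTf, 2,6-lutidine, CH2Cl2, −78 → 0 °C
Reagents that add atoms: tert-butyldimethylsilyl triflate, CC(C)(C)[Si](C)(C)OS(=O)(=O)C(F)(F)F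
Why: Silylation of the hindered secondary alcohol with the silyl triflate should block retro-aldol cleavage and install the group that later steers the epoxidation.

**Step 4**
Reactants: 5 (2S,3S)-2-allyl-3-[(tert-butyldimethylsilyl)oxy]-2-methylcyclohexan-1-one
Product: 7 (5S,6S)-6-allyl-5-[(tert-butyldimethylsilyl)oxy]-6-methylcyclohex-2-en-1-one, via TMS enol ether 6 (not isolated)
Conditions: LDA, TMSCl, THF, −78 °C; then Pd(OAc)2, MeCN, rt
Reagents that add atoms: none
Why: Saegusa–Ito oxidation: enolisation is possible only at the single α-CH2, and Pd(II) dehydrosilylation of the enol ether should give the enone.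

**Step 5**
Reactants: 7 (5S,6S)-6-allyl-5-[(tert-butyldimethylsilyl)oxy]-6-methylcyclohex-2-en-1-one; 8 isopropylmagnesium chloride
Product: 10 (5S,6S)-6-allyl-5-[(tert-butyldimethylsilyl)oxy]-3-isopropyl-6-methylcyclohex-2-en-1-one, via TMS enol ether 9 (not isolated)
Conditions: iPrMgCl, CuBr·SMe2 (10 mol %), TMSCl, THF, −78 °C; then Pd(OAc)2, MeCN, rt
Reagents that add atoms: isopropylmagnesium chloride (8), CC(C)[Mg]Cl
Why: Copper-catalysed, TMSCl-accelerated conjugate addition followed by a second Saegusa–Ito oxidation should re-form the enone with isopropyl on the β-carbon; the transient stereocentre is erased.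

**Step 6**
Reactants: 10 (5S,6S)-6-allyl-5-[(tert-butyldimethylsilyl)oxy]-3-isopropyl-6-methylcyclohex-2-en-1-one
Product: 11 (1S,3S,4S,6R)-3-allyl-4-[(tert-butyldimethylsilyl)oxy]-6-isopropyl-3-methyl-7-oxabicyclo[4.1.0]heptan-2-one
Conditions: 30 % H2O2, NaOH (cat.), MeOH, 0 °C
Reagents that add atoms: hydrogen peroxide, OO
Why: Weitz–Scheffer nucleophilic epoxidation touches only the enone, and hydroperoxide should add to the β-carbon anti to the C5 silyloxy group (as 5-substituted cyclohexenones generally do), placing the oxirane trans to OTBS and cis to the ring methyl, which sets C3.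

**Step 7**
Reactants: 11 (1S,3S,4S,6R)-3-allyl-4-[(tert-butyldimethylsilyl)oxy]-6-isopropyl-3-methyl-7-oxabicyclo[4.1.0]heptan-2-one
Product: 13 methyl (1R,2R,3S,5R)-2-allyl-3-[(tert-butyldimethylsilyl)oxy]-5-hydroxy-5-isopropyl-2-methylcyclopentane-1-carboxylate, via hemiketal alkoxide 12 (not isolated)
Conditions: NaOMe, MeOH, 0 → 50 °C; then aq NH4Cl
Reagents that add atoms: methanol (delivered as sodium methoxide), CO
Why: Proposed new method: methoxide adds reversibly to the non-enolisable, oxirane-activated ketone of 11 to give hemiketal alkoxide 12, whose O⁻ pushes the ring bond C4–C8a onto the oxirane CH (C3a) from the rear of the C3a–O bond, so that C4 leaves the ring as the ester carbon and the cyclohexanone becomes the cyclopentane (a semibenzilic, i.e. quasi-Favorskii, 1,2-shift with an epoxide as nucleofuge); the closest known reaction types are the alkoxide-induced Favorskii contraction of 2,3-epoxycyclohexanones to 2-hydroxycyclopentanecarboxylates and the quasi-Favorskii rearrangement of α-halo ketones without α′-hydrogens. No ring is closed by a cyclisation: the five-membered ring arises from the six-membered one by loss of one ring atom through a suprafacial 1,2-alkyl shift with backside displacement at C3a. C3a is set by inversion at the oxirane carbon and should also be the more stable ester epimer (trans to isopropyl and allyl), the C3 carbinol keeps the oxirane configuration and C8a migrates with retention. The step needs the shift to beat methoxide opening of the oxirane, enolate-type Favorskii closure and ionisation at the tertiary oxirane carbon: the α′-carbon is quaternary, the medium is basic, both neighbours of C3a are fully substituted, and in the half-chair with pseudo-equatorial OTBS the C4–C8a bond lies anti to the breaking C–O bond. The tertiary alkoxide that is released regenerates methoxide, and loss of oxirane strain plus ester formation should make the step strongly downhill.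

**Step 8**
Reactants: 13 methyl (1R,2R,3S,5R)-2-allyl-3-[(tert-butyldimethylsilyl)oxy]-5-hydroxy-5-isopropyl-2-methylcyclopentane-1-carboxylate
Product: 14 (1R,2R,3S,5R)-2-allyl-3-[(tert-butyldimethylsilyl)oxy]-5-hydroxy-5-isopropyl-N-methoxy-N,2-dimethylcyclopentane-1-carboxamide
Conditions: MeNH(OMe)·HCl, iPrMgCl, THF, −20 → 0 °C
Reagents that add atoms: N,O-dimethylhydroxylamine hydrochloride, CNOC.Cl
Why: Aminolysis of the methyl ester by the chloromagnesium amide (Weinreb amide synthesis) should be assisted by the neighbouring cis magnesium alkoxide and touches no stereocentre.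

**Step 9**
Reactants: 14 (1R,2R,3S,5R)-2-allyl-3-[(tert-butyldimethylsilyl)oxy]-5-hydroxy-5-isopropyl-N-methoxy-N,2-dimethylcyclopentane-1-carboxamide; 15 2-methylallylmagnesium chloride
Product: 16 1-[(1R,2R,3S,5R)-2-allyl-3-[(tert-butyldimethylsilyl)oxy]-5-hydroxy-5-isopropyl-2-methylcyclopentyl]-3-methylbut-3-en-1-one
Conditions: 2-methylallylmagnesium chloride, THF, −78 → −20 °C; cold aq NH4Cl
Reagents that add atoms: 2-methylallylmagnesium chloride (15), C=C(C)C[Mg]Cl
Why: Weinreb ketone synthesis should stop at single addition, and a cold buffered quench should keep the β,γ-unsaturated ketone out of conjugation.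

**Step 10**
Reactants: 16 1-[(1R,2R,3S,5R)-2-allyl-3-[(tert-butyldimethylsilyl)oxy]-5-hydroxy-5-isopropyl-2-methylcyclopentyl]-3-methylbut-3-en-1-one
Product: 17 (1S,3R,3aR,8aR)-1-[(tert-butyldimethylsilyl)oxy]-3-hydroxy-3-isopropyl-6,8a-dimethyl-2,3,3a,5,8,8a-hexahydroazulen-4(1H)-one
Conditions: Grubbs II (5 mol %), 1,4-benzoquinone (10 mol %), CH2Cl2 (2 mM), 40 °C
Reagents that add atoms: none
Why: Ring-closing metathesis of the allyl and methallyl groups, which are trans on the cyclopentane, should close the seven-membered ring with the trisubstituted C6=C7 olefin and give the trans-fused skeleton; benzoquinone suppresses Ru–H olefin migration.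

**Step 11**
Reactants: 17 (1S,3R,3aR,8aR)-1-[(tert-butyldimethylsilyl)oxy]-3-hydroxy-3-isopropyl-6,8a-dimethyl-2,3,3a,5,8,8a-hexahydroazulen-4(1H)-one
Product: 18 (1S,3R,3aS,4S,8aR)-1-[(tert-butyldimethylsilyl)oxy]-3-isopropyl-6,8a-dimethyl-1,2,3,3a,4,5,8,8a-octahydroazulene-3,4-diol
Conditions: Me4NBH(OAc)3, MeCN/AcOH 1:1, −30 → −20 °C
Reagents that add atoms: none
Why: Evans–Saksena hydroxyl-directed reduction: the C3 hydroxyl, cis to the acyl carbon, should bind boron and deliver hydride to the face of the C4 carbonyl that it overhangs, giving the 1,3-anti diol with the 4S carbinol.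

**Step 12**
Reactants: 18 (1S,3R,3aS,4S,8aR)-1-[(tert-butyldimethylsilyl)oxy]-3-isopropyl-6,8a-dimethyl-1,2,3,3a,4,5,8,8a-octahydroazulene-3,4-diol; 19 4-[(tert-butyldimethylsilyl)oxy]benzoic acid
Product: 20 (1S,3R,3aS,4S,8aR)-1-[(tert-butyldimethylsilyl)oxy]-3-hydroxy-3-isopropyl-6,8a-dimethyl-1,2,3,3a,4,5,8,8a-octahydroazulen-4-yl 4-[(tert-butyldimethylsilyl)oxy]benzoate
Conditions: DCC, DMAP (cat.), CH2Cl2, rt
Reagents that add atoms: 4-[(tert-butyldimethylsilyl)oxy]benzoic acid (19), CC(C)(C)[Si](C)(C)Oc1ccc(cc1)C(=O)O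
Why: Steglich esterification should acylate the only secondary hydroxyl, the tertiary carbinol being inert, with retention at C4.

**Step 13**
Reactants: 20 (1S,3R,3aS,4S,8aR)-1-[(tert-butyldimethylsilyl)oxy]-3-hydroxy-3-isopropyl-6,8a-dimethyl-1,2,3,3a,4,5,8,8a-octahydroazulen-4-yl 4-[(tert-butyldimethylsilyl)oxy]benzoate
Product: 21 target
Conditions: HF·pyridine, pyridine/THF, 0 °C → rt
Reagents that add atoms: none
Why: Fluoride desilylation under buffered conditions should remove the aryl and the alkyl TBS ethers while the benzoate, the tertiary alcohol and the trisubstituted olefin remain intact.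

**Compound list**
1 | 2-methylcyclohexane-1,3-dione | CC1C(=O)CCCC1=O | starting material
2 | allyl bromide | C=CCBr | starting material
3 | 2-allyl-2-methylcyclohexane-1,3-dione | C=CCC1(C)C(=O)CCCC1=O | intermediate
4 | (2S,3S)-2-allyl-3-hydroxy-2-methylcyclohexan-1-one (OH cis to allyl) | C=CC[C@@]1(C)[C@@H](O)CCCC1=O | intermediate
5 | (2S,3S)-2-allyl-3-[(tert-butyldimethylsilyl)oxy]-2-methylcyclohexan-1-one | C=CC[C@@]1(C)[C@@H](O[Si](C)(C)C(C)(C)C)CCCC1=O | intermediate
6 | trimethylsilyl enol ether of 5 | C=CC[C@@]1(C)[C@@H](O[Si](C)(C)C(C)(C)C)CCC=C1O[Si](C)(C)C | intermediate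
7 | (5S,6S)-6-allyl-5-[(tert-butyldimethylsilyl)oxy]-6-methylcyclohex-2-en-1-one | C=CC[C@@]1(C)[C@@H](O[Si](C)(C)C(C)(C)C)CC=CC1=O | intermediate
8 | isopropylmagnesium chloride | CC(C)[Mg]Cl | starting material
9 | trimethylsilyl enol ether of the 3-isopropyl ketone (isopropyl trans to OTBS) | C=CC[C@@]1(C)[C@@H](O[Si](C)(C)C(C)(C)C)C[C@H](C(C)C)C=C1O[Si](C)(C)C | intermediate
10 | (5S,6S)-6-allyl-5-[(tert-butyldimethylsilyl)oxy]-3-isopropyl-6-methylcyclohex-2-en-1-one | C=CC[C@@]1(C)[C@@H](O[Si](C)(C)C(C)(C)C)CC(C(C)C)=CC1=O | intermediate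
11 | (1S,3S,4S,6R)-3-allyl-4-[(tert-butyldimethylsilyl)oxy]-6-isopropyl-3-methyl-7-oxabicyclo[4.1.0]heptan-2-one (oxirane trans to OTBS, cis to the ring methyl) | C=CC[C@@]1(C)[C@@H](O[Si](C)(C)C(C)(C)C)C[C@]2(C(C)C)O[C@@H]2C1=O | intermediate
12 | sodium hemiketal alkoxide (methoxide adduct at the carbonyl of 11) | C=CC[C@@]1(C)[C@@H](O[Si](C)(C)C(C)(C)C)C[C@]2(C(C)C)O[C@@H]2C1([O-])OC.[Na+] | intermediate
13 | methyl (1R,2R,3S,5R)-2-allyl-3-[(tert-butyldimethylsilyl)oxy]-5-hydroxy-5-isopropyl-2-methylcyclopentane-1-carboxylate | C=CC[C@]1(C)[C@@H](C(=O)OC)[C@](O)(C(C)C)C[C@@H]1O[Si](C)(C)C(C)(C)C | intermediate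
14 | (1R,2R,3S,5R)-2-allyl-3-[(tert-butyldimethylsilyl)oxy]-5-hydroxy-5-isopropyl-N-methoxy-N,2-dimethylcyclopentane-1-carboxamide | C=CC[C@]1(C)[C@@H](C(=O)N(C)OC)[C@](O)(C(C)C)C[C@@H]1O[Si](C)(C)C(C)(C)C | intermediate
15 | 2-methylallylmagnesium chloride | C=C(C)C[Mg]Cl | starting material
16 | 1-[(1R,2R,3S,5R)-2-allyl-3-[(tert-butyldimethylsilyl)oxy]-5-hydroxy-5-isopropyl-2-methylcyclopentyl]-3-methylbut-3-en-1-one | C=CC[C@]1(C)[C@@H](C(=O)CC(C)=C)[C@](O)(C(C)C)C[C@@H]1O[Si](C)(C)C(C)(C)C | intermediate
17 | (1S,3R,3aR,8aR)-1-[(tert-butyldimethylsilyl)oxy]-3-hydroxy-3-isopropyl-6,8a-dimethyl-2,3,3a,5,8,8a-hexahydroazulen-4(1H)-one | CC1=CC[C@]2(C)[C@@H](C(=O)C1)[C@](O)(C(C)C)C[C@@H]2O[Si](C)(C)C(C)(C)C | intermediate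
18 | (1S,3R,3aS,4S,8aR)-1-[(tert-butyldimethylsilyl)oxy]-3-isopropyl-6,8a-dimethyl-1,2,3,3a,4,5,8,8a-octahydroazulene-3,4-diol | CC1=CC[C@]2(C)[C@@H]([C@@H](O)C1)[C@](O)(C(C)C)C[C@@H]2O[Si](C)(C)C(C)(C)C | intermediate
19 | 4-[(tert-butyldimethylsilyl)oxy]benzoic acid | CC(C)(C)[Si](C)(C)Oc1ccc(cc1)C(=O)O | starting material
20 | (1S,3R,3aS,4S,8aR)-1-[(tert-butyldimethylsilyl)oxy]-3-hydroxy-3-isopropyl-6,8a-dimethyl-1,2,3,3a,4,5,8,8a-octahydroazulen-4-yl 4-[(tert-butyldimethylsilyl)oxy]benzoate | CC1=CC[C@]2(C)[C@@H]([C@@H](OC(=O)c3ccc(O[Si](C)(C)C(C)(C)C)cc3)C1)[C@](O)(C(C)C)C[C@@H]2O[Si](C)(C)C(C)(C)C | intermediate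
21 | (1S,3R,3aS,4S,8aR)-1,3-dihydroxy-3-isopropyl-6,8a-dimethyl-1,2,3,3a,4,5,8,8a-octahydroazulen-4-yl 4-hydroxybenzoate | CC1=CC[C@]2(C)[C@@H]([C@@H](OC(=O)c3ccc(O)cc3)C1)[C@](O)(C(C)C)C[C@@H]2O | target

Total step count: 13. Longest linear sequence: 13 steps (1 → 21).

**Steps most likely to fail**

1. Step 7 (proposed new method). Risk: the hemiketal alkoxide may form too sparingly or push too weakly to displace the oxirane oxygen, so that slow methoxide opening of the oxirane or simple recovery takes over. Fallback with known chemistry, setting out from 11 and returning at 13: reductive opening of the oxirane at the α-carbon (SmI2, THF/MeOH, −90 °C) should give the β-hydroxy ketone F1. TESOTf/2,6-lutidine should give its triethylsilyl ether F2. Claisen trifluoroacetylation (LiHMDS, CF3CO2CH2CF3, −78 °C) should give the 6-trifluoroacetyl ketone F3, and deacylative diazo transfer (MsN3, Et3N, MeCN/H2O) the α-diazo ketone F4. Irradiation in methanol (photochemical Wolff rearrangement, the same C8a migration, ketene trapped by methanol), followed by NaOMe equilibration at the ester-bearing carbon, should give the silyl-protected ester F5. Selective removal of the triethylsilyl group (HF·pyridine, 0 °C) returns 13.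

2. Step 11. Risk: poor facial selectivity, because the hindered tertiary hydroxyl may exchange onto boron more slowly than undirected hydride transfer occurs. Fallback from 17, returning at 20: reduction with a bulky external hydride (L-Selectride, THF, −78 °C) from the exposed face, opposite to the angular methyl and the C3 hydroxyl, should give the C4-epimeric diol F6. Mitsunobu esterification with acid 19 (PPh3, DIAD, toluene) then inverts C4 and installs the aryl ester in one operation, giving 20.

3. Step 8. Risk: no aminolysis at the doubly neopentyl ester carbonyl, or retro-aldol opening of the magnesium aldolate on warming. Fallback from 13, returning at 16: DIBAL-H reduction (CH2Cl2, −78 → 0 °C) should give the primary alcohol F7. TEMPO/PhI(OAc)2 oxidation of the primary hydroxyl should give the aldehyde F8. Addition of 15 should give the homoallylic carbinol F9 as an epimer mixture, and Dess–Martin oxidation converges both epimers on ketone 16.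

**Further compounds**
F1 | step 7 | 2-allyl-3-[(tert-butyldimethylsilyl)oxy]-5-hydroxy-5-isopropyl-2-methylcyclohexan-1-one (configuration as in 11) | C=CC[C@@]1(C)[C@@H](O[Si](C)(C)C(C)(C)C)C[C@@](O)(C(C)C)CC1=O
F2 | step 7 | triethylsilyl ether of F1 | C=CC[C@@]1(C)[C@@H](O[Si](C)(C)C(C)(C)C)C[C@@](O[Si](CC)(CC)CC)(C(C)C)CC1=O
F3 | step 7 | 6-trifluoroacetyl derivative of F2 | C=CC[C@@]1(C)[C@@H](O[Si](C)(C)C(C)(C)C)C[C@@](O[Si](CC)(CC)CC)(C(C)C)C(C(=O)C(F)(F)F)C1=O
F4 | step 7 | 6-diazo derivative of F2 | C=CC[C@@]1(C)[C@@H](O[Si](C)(C)C(C)(C)C)C[C@@](O[Si](CC)(CC)CC)(C(C)C)C(=[N+]=[N-])C1=O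
F5 | step 7 | O-triethylsilyl ether of 13 | C=CC[C@]1(C)[C@@H](C(=O)OC)[C@](O[Si](CC)(CC)CC)(C(C)C)C[C@@H]1O[Si](C)(C)C(C)(C)C
F6 | step 11 | C4 epimer of diol 18 | CC1=CC[C@]2(C)[C@@H]([C@H](O)C1)[C@](O)(C(C)C)C[C@@H]2O[Si](C)(C)C(C)(C)C
F7 | step 8 | (1S,2R,3S,5R)-2-allyl-3-[(tert-butyldimethylsilyl)oxy]-1-(hydroxymethyl)-5-isopropyl-2-methylcyclopentan-5-ol (primary alcohol from 13) | C=CC[C@]1(C)[C@@H](CO)[C@](O)(C(C)C)C[C@@H]1O[Si](C)(C)C(C)(C)C
F8 | step 8 | corresponding cyclopentanecarbaldehyde | C=CC[C@]1(C)[C@@H](C=O)[C@](O)(C(C)C)C[C@@H]1O[Si](C)(C)C(C)(C)C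
F9 | step 8 | homoallylic carbinol from F8 and 15 (both carbinol epimers) | C=CC[C@]1(C)[C@@H](C(O)CC(C)=C)[C@](O)(C(C)C)C[C@@H]1O[Si](C)(C)C(C)(C)C
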